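**Retrosynthetic overview**
1. Target ⇐ global desilylation ⇐ ring-closing metathesis at C1=C10 (ring-cis trisubstituted alkene) of an acyclic triene ester; the ten-membered carbocycle is formed last.
2. C8 ester ⇐ Yamaguchi coupling with a Roche-ester-derived acid; C7–C8 bond with the C7 and C8 stereocentres ⇐ intermolecular Nozaki–Hiyama (Barbier-type) allylation of 3-methylbut-3-enal with a (5R)-3-(bromomethyl)butenolide.
3. Butenolide (formed first; it becomes the α-methylene-γ-lactone during the allylation) ⇐ Pd-catalysed carbonylative lactonisation of a (Z)-iodo-allylic alcohol ⇐ directed hydroalumination/iodination of an (R)-propargylic alcohol.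
4. Propargylic alcohol (C6) ⇐ catalytic asymmetric alkynylation of a (Z)-enal; enal (C4=C5 geometry) ⇐ syn-carbocupration of a 4-silyloxybut-2-ynoate.

Assumption: the SMILES is read literally, i.e. trans-fused 6,12-lactone (6R,7R), 8S ester, (2′R) side chain, CH2OH cis to C6 on C4=C5, and the two ring carbons cis on C1=C10.

Germacrane numbering (C1–C15) is used for orientation. TBS-oxy = tert-butyldimethylsilyloxy; PMB-oxy = (4-methoxybenzyl)oxy.

**Step 1**
Reactants: 1 tert-butyldimethyl(prop-2-yn-1-yloxy)silane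
Product: 3 methyl 4-(TBS-oxy)but-2-ynoate, via lithium acetylide 2 (not isolated)
Conditions: n-BuLi, THF, −78 °C; then ClCO2Me, −78 → 0 °C
Reagents that add atoms: methyl chloroformate, COC(=O)Cl
Why: Deprotonation of the terminal alkyne and C-acylation of the acetylide with a chloroformate is a standard alkynoate synthesis and involves no stereocentre.

**Step 2**
Reactants: 3 methyl 4-(TBS-oxy)but-2-ynoate; 4 but-3-en-1-ylmagnesium bromide
Product: 7 methyl (2Z)-3-[(TBS-oxy)methyl]hepta-2,6-dienoate, via but-3-enylcopper 5 (not isolated), via alkenylcopper adduct 6 (not isolated)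
Conditions: 4, CuBr·SMe2 (1:1, 1.5 equiv), THF, −78 °C; add 3, −78 °C, 1 h; sat. aq. NH4Cl at −78 °C
Reagents that add atoms: none
Why: Organocopper conjugate addition to the ynoate is a syn-carbocupration, and cold protonation of the alkenylcopper with retention places the ester cis to CH2OTBS, which fixes the C4=C5 geometry of the target.

**Step 3**
Reactants: 7 methyl (2Z)-3-[(TBS-oxy)methyl]hepta-2,6-dienoate
Product: 8 (2Z)-3-[(TBS-oxy)methyl]hepta-2,6-dien-1-ol
Conditions: i-Bu2AlH (2.2 equiv), CH2Cl2, −78 °C; aq. KNaC4H4O6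
Reagents that add atoms: none
Why: 1,2-Reduction of an enoate with i-Bu2AlH at low temperature gives the allylic alcohol without touching the alkene geometry or the silyl ether.

**Step 4**
Reactants: 8 (2Z)-3-[(TBS-oxy)methyl]hepta-2,6-dien-1-ol
Product: 9 (2Z)-3-[(TBS-oxy)methyl]hepta-2,6-dienal
Conditions: MnO2 (20 equiv), CH2Cl2, rt
Reagents that add atoms: none
Why: Neutral heterogeneous MnO2 oxidation is selective for allylic alcohols and avoids the acid or base that would isomerise the (Z)-enal.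

**Step 5**
Reactants: 9 (2Z)-3-[(TBS-oxy)methyl]hepta-2,6-dienal; 10 1-methoxy-4-[(prop-2-yn-1-yloxy)methyl]benzene
Product: 12 (4R,5Z)-6-[(TBS-oxy)methyl]-1-(PMB-oxy)deca-5,9-dien-2-yn-4-ol, via alkynyl(methyl)zinc 11 (not isolated)
Conditions: 10 (3 equiv), Me2Zn (3 equiv), (S,S)-ProPhenol (20 mol%), Ph3PO (40 mol%), toluene, 0 → 4 °C, 48 h; aq. NH4Cl
Reagents that add atoms: none
Why: Trost's dinuclear zinc–ProPhenol alkynylation, developed for α,β-unsaturated aldehydes, adds the zinc acetylide to the Si face of the enal and so sets C6 as 4R (sense and ee are checked by Mosher ester analysis, the antipodal ligand being equally available).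

**Step 6**
Reactants: 12 (4R,5Z)-6-[(TBS-oxy)methyl]-1-(PMB-oxy)deca-5,9-dien-2-yn-4-ol
Product: 14 (2Z,4R,5Z)-6-[(TBS-oxy)methyl]-2-iodo-1-(PMB-oxy)deca-2,5,9-trien-4-ol, via cyclic vinylalanate 13 (not isolated)
Conditions: NaAlH2(OCH2CH2OMe)2 (1.5 equiv), THF, 0 °C → rt; EtOAc, −78 °C; then I2, THF, −78 → 0 °C
Reagents that add atoms: iodine, II
Why: Alkoxide-directed trans-hydroalumination delivers hydride to the proximal alkyne carbon and aluminium to the distal one inside a five-membered chelate, and iodinolysis with retention gives the vinyl iodide with iodine cis to the carbinol carbon (Corey-type hydroalumination–iodination).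

**Step 7**
Reactants: 14 (2Z,4R,5Z)-6-[(TBS-oxy)methyl]-2-iodo-1-(PMB-oxy)deca-2,5,9-trien-4-ol
Product: 15 (5R)-5-{(1Z)-2-[(TBS-oxy)methyl]hexa-1,5-dien-1-yl}-3-[(PMB-oxy)methyl]furan-2(5H)-one
Conditions: PdCl2(PPh3)2 (5 mol%), CO (1 atm), K2CO3 (2 equiv), THF, 40 °C
Reagents that add atoms: carbon monoxide, [C-]#[O+]
Why: Oxidative addition of zerovalent palladium to the vinyl iodide, CO insertion and capture of the acyl–palladium by the cis-disposed C6 hydroxyl close the butenolide (carbonylative lactonisation) without touching the stereocentre.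

**Step 8**
Reactants: 15 (5R)-5-{(1Z)-2-[(TBS-oxy)methyl]hexa-1,5-dien-1-yl}-3-[(PMB-oxy)methyl]furan-2(5H)-one
Product: 16 (5R)-5-{(1Z)-2-[(TBS-oxy)methyl]hexa-1,5-dien-1-yl}-3-(hydroxymethyl)furan-2(5H)-one
Conditions: DDQ (1.3 equiv), CH2Cl2/pH 7 buffer (10:1), 0 °C
Reagents that add atoms: none
Why: Oxidative cleavage of the electron-rich PMB ether by DDQ is orthogonal to the TBS ether and far faster than any hydride abstraction from the acyloxy-substituted C6–H.

**Step 9**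
Reactants: 16 (5R)-5-{(1Z)-2-[(TBS-oxy)methyl]hexa-1,5-dien-1-yl}-3-(hydroxymethyl)furan-2(5H)-one
Product: 17 (5R)-3-(bromomethyl)-5-{(1Z)-2-[(TBS-oxy)methyl]hexa-1,5-dien-1-yl}furan-2(5H)-one
Conditions: CBr4 (1.3 equiv), PPh3 (1.4 equiv), CH2Cl2, 0 °C
Reagents that add atoms: carbon tetrabromide, BrC(Br)(Br)Br
Why: The Appel reaction converts the primary allylic alcohol into the bromide under neutral conditions that spare the base-sensitive γ-stereocentre of the butenolide.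

**Step 10**
Reactants: 18 3-methylbut-3-en-1-ol
Product: 19 3-methylbut-3-enal
Conditions: Dess–Martin periodinane (1.1 equiv), CH2Cl2, 0 °C → rt; cold aq. NaHCO3/Na2S2O3 wash; dried solution used at once
Reagents that add atoms: none
Why: Dess–Martin oxidation is fast and mild enough to give the β,γ-unsaturated aldehyde before it isomerises into conjugation.

**Step 11**
Reactants: 17 (5R)-3-(bromomethyl)-5-{(1Z)-2-[(TBS-oxy)methyl]hexa-1,5-dien-1-yl}furan-2(5H)-one; 19 3-methylbut-3-enal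
Product: 21 (4R,5R)-5-{(1Z)-2-[(TBS-oxy)methyl]hexa-1,5-dien-1-yl}-4-[(1S)-1-hydroxy-3-methylbut-3-en-1-yl]-3-methylideneoxolan-2-one, via allylchromium dichloride 20 (not isolated)
Conditions: CrCl2 (4 equiv), 19 (2 equiv), THF, 0 °C → rt, 12 h; aq. NH4Cl
Reagents that add atoms: none
Why: In this Nozaki–Hiyama (Barbier-type) carbonyl allylation the σ-allyl trivalent chromium species adds with allylic transposition through a closed chair transition state, where the ring-locked allyl geometry with the aldehyde chain equatorial gives the 7,8-anti relationship (8S) and attack on the face opposite the C6 alkenyl group gives the 6,7-trans lactone (7R), the ring alkene becoming the exocyclic methylene.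

**Step 12**
Reactants: 22 methyl (2R)-3-hydroxy-2-methylpropanoate
Product: 23 methyl (2R)-2-methyl-3-(TBS-oxy)propanoate
Conditions: TBSCl (1.2 equiv), imidazole (2 equiv), CH2Cl2, 0 °C → rt
Reagents that add atoms: tert-butyldimethylsilyl chloride, CC(C)(C)[Si](C)(C)Cl
Why: Imidazole-promoted silylation of the primary alcohol is quantitative and leaves the α-stereocentre of the Roche ester untouched.

**Step 13**
Reactants: 23 methyl (2R)-2-methyl-3-(TBS-oxy)propanoate
Product: 25 (2R)-2-methyl-3-(TBS-oxy)propanoic acid, via lithium carboxylate 24 (not isolated)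
Conditions: LiOH·H2O (3 equiv), THF/MeOH/H2O (3:1:1), 0 °C → rt; then 1 M HCl to pH 4, 0 °C
Reagents that add atoms: lithium hydroxide, [Li+].[OH-]
Why: Mild saponification of the methyl ester followed by cold, brief acidification gives the acid without epimerisation or loss of the silyl ether.

**Step 14**
Reactants: 21 (4R,5R)-5-{(1Z)-2-[(TBS-oxy)methyl]hexa-1,5-dien-1-yl}-4-[(1S)-1-hydroxy-3-methylbut-3-en-1-yl]-3-methylideneoxolan-2-one; 25 (2R)-2-methyl-3-(TBS-oxy)propanoic acid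
Product: 27 (1S)-1-[(2R,3R)-2-{(1Z)-2-[(TBS-oxy)methyl]hexa-1,5-dien-1-yl}-4-methylidene-5-oxooxolan-3-yl]-3-methylbut-3-en-1-yl (2R)-2-methyl-3-(TBS-oxy)propanoate, via mixed anhydride 26 (not isolated)
Conditions: 25 (2 equiv), 2,4,6-Cl3C6H2COCl (2 equiv), Et3N (3 equiv), toluene, rt, 1 h; then 21, DMAP (2 equiv), rt
Reagents that add atoms: none
Why: Yamaguchi esterification acylates the hindered secondary C8 hydroxyl at oxygen, so C8 keeps its configuration, and the near-neutral conditions avoid translactonisation.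

**Step 15**
Reactants: 27 (1S)-1-[(2R,3R)-2-{(1Z)-2-[(TBS-oxy)methyl]hexa-1,5-dien-1-yl}-4-methylidene-5-oxooxolan-3-yl]-3-methylbut-3-en-1-yl (2R)-2-methyl-3-(TBS-oxy)propanoate
Product: 28 (3aR,4S,6Z,10Z,11aR)-6-methyl-3-methylidene-2-oxo-10-[(TBS-oxy)methyl]-2,3,3a,4,5,8,9,11a-octahydrocyclodeca[b]furan-4-yl (2R)-2-methyl-3-(TBS-oxy)propanoate
Conditions: second-generation Grubbs catalyst RuCl2(=CHPh)(PCy3)(H2IMes) (3 × 5 mol%), 1,4-benzoquinone (30 mol%), toluene (1 mM), 80 °C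
Reagents that add atoms: none
Why: Ring-closing metathesis between the terminal vinyl group and the isopropenyl group closes the ten-membered ring at C1=C10, where the less strained ring-cis (6Z) trisubstituted alkene is expected (checked by NOE) and the trisubstituted C4=C5 and electron-poor exocyclic alkenes are poor partners.

**Step 16**
Reactants: 28 (3aR,4S,6Z,10Z,11aR)-6-methyl-3-methylidene-2-oxo-10-[(TBS-oxy)methyl]-2,3,3a,4,5,8,9,11a-octahydrocyclodeca[b]furan-4-yl (2R)-2-methyl-3-(TBS-oxy)propanoate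
Product: 29 (3aR,4S,6Z,10Z,11aR)-10-(hydroxymethyl)-6-methyl-3-methylidene-2-oxo-2,3,3a,4,5,8,9,11a-octahydrocyclodeca[b]furan-4-yl (2R)-3-hydroxy-2-methylpropanoate
Conditions: HF·pyridine, pyridine/THF, 0 °C → rt
Reagents that add atoms: none
Why: Buffered fluoride cleaves both primary TBS ethers under weakly acidic, non-nucleophilic conditions that leave the α-methylene lactone, the ester and its α-stereocentre intact.

**Compound list**
1 | tert-butyldimethyl(prop-2-yn-1-yloxy)silane | C#CCO[Si](C)(C)C(C)(C)C | starting material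
2 | [3-(TBS-oxy)prop-1-yn-1-yl]lithium | [Li]C#CCO[Si](C)(C)C(C)(C)C | intermediate (not isolated)
3 | methyl 4-(TBS-oxy)but-2-ynoate | COC(=O)C#CCO[Si](C)(C)C(C)(C)C | intermediate
4 | but-3-en-1-ylmagnesium bromide | C=CCC[Mg]Br | starting material
5 | but-3-en-1-ylcopper (MgBr2·SMe2 complex) | C=CCC[Cu] | intermediate (not isolated)
6 | methyl (2E)-2-cuprio-3-[(TBS-oxy)methyl]hepta-2,6-dienoate (Cu cis to butenyl) | COC(=O)/C([Cu])=C(\CO[Si](C)(C)C(C)(C)C)CCC=C | intermediate (not isolated)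
7 | methyl (2Z)-3-[(TBS-oxy)methyl]hepta-2,6-dienoate | COC(=O)/C=C(\CO[Si](C)(C)C(C)(C)C)CCC=C | intermediate
8 | (2Z)-3-[(TBS-oxy)methyl]hepta-2,6-dien-1-ol | OC/C=C(\CO[Si](C)(C)C(C)(C)C)CCC=C | intermediate
9 | (2Z)-3-[(TBS-oxy)methyl]hepta-2,6-dienal | O=C/C=C(\CO[Si](C)(C)C(C)(C)C)CCC=C | intermediate
10 | 1-methoxy-4-[(prop-2-yn-1-yloxy)methyl]benzene | C#CCOCc1ccc(OC)cc1 | starting material
11 | methyl[3-(PMB-oxy)prop-1-yn-1-yl]zinc | C[Zn]C#CCOCc1ccc(OC)cc1 | intermediate (not isolated)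
12 | (4R,5Z)-6-[(TBS-oxy)methyl]-1-(PMB-oxy)deca-5,9-dien-2-yn-4-ol | COc1ccc(COCC#C[C@H](O)/C=C(\CO[Si](C)(C)C(C)(C)C)CCC=C)cc1 | intermediate
13 | sodium (5R)-5-{(1Z)-2-[(TBS-oxy)methyl]hexa-1,5-dien-1-yl}-2,2-bis(2-methoxyethoxy)-3-[(PMB-oxy)methyl]-2,5-dihydro-1,2-oxaluminol-2-uide | [Na+].COCCO[Al-]1(OCCOC)O[C@H](/C=C(\CO[Si](C)(C)C(C)(C)C)CCC=C)C=C1COCc1ccc(OC)cc1 | intermediate (not isolated)
14 | (2Z,4R,5Z)-6-[(TBS-oxy)methyl]-2-iodo-1-(PMB-oxy)deca-2,5,9-trien-4-ol | COc1ccc(COC/C(I)=C/[C@H](O)/C=C(\CO[Si](C)(C)C(C)(C)C)CCC=C)cc1 | intermediate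
15 | (5R)-5-{(1Z)-2-[(TBS-oxy)methyl]hexa-1,5-dien-1-yl}-3-[(PMB-oxy)methyl]furan-2(5H)-one | COc1ccc(COCC2=C[C@@H](/C=C(\CO[Si](C)(C)C(C)(C)C)CCC=C)OC2=O)cc1 | intermediate
16 | (5R)-5-{(1Z)-2-[(TBS-oxy)methyl]hexa-1,5-dien-1-yl}-3-(hydroxymethyl)furan-2(5H)-one | OCC1=C[C@@H](/C=C(\CO[Si](C)(C)C(C)(C)C)CCC=C)OC1=O | intermediate
17 | (5R)-3-(bromomethyl)-5-{(1Z)-2-[(TBS-oxy)methyl]hexa-1,5-dien-1-yl}furan-2(5H)-one | BrCC1=C[C@@H](/C=C(\CO[Si](C)(C)C(C)(C)C)CCC=C)OC1=O | intermediate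
18 | 3-methylbut-3-en-1-ol | CC(=C)CCO | starting material
19 | 3-methylbut-3-enal | CC(=C)CC=O | intermediate
20 | dichloro{[(5R)-5-{(1Z)-2-[(TBS-oxy)methyl]hexa-1,5-dien-1-yl}-2-oxo-2,5-dihydrofuran-3-yl]methyl}chromium | Cl[Cr](Cl)CC1=C[C@@H](/C=C(\CO[Si](C)(C)C(C)(C)C)CCC=C)OC1=O | intermediate (not isolated)
21 | (4R,5R)-5-{(1Z)-2-[(TBS-oxy)methyl]hexa-1,5-dien-1-yl}-4-[(1S)-1-hydroxy-3-methylbut-3-en-1-yl]-3-methylideneoxolan-2-one | C=C1C(=O)O[C@H](/C=C(\CO[Si](C)(C)C(C)(C)C)CCC=C)[C@H]1[C@@H](O)CC(C)=C | intermediate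
22 | methyl (2R)-3-hydroxy-2-methylpropanoate | C[C@H](CO)C(=O)OC | starting material
23 | methyl (2R)-2-methyl-3-(TBS-oxy)propanoate | C[C@H](CO[Si](C)(C)C(C)(C)C)C(=O)OC | intermediate
24 | lithium (2R)-2-methyl-3-(TBS-oxy)propanoate | C[C@H](CO[Si](C)(C)C(C)(C)C)C(=O)[O-].[Li+] | intermediate (not isolated)
25 | (2R)-2-methyl-3-(TBS-oxy)propanoic acid | C[C@H](CO[Si](C)(C)C(C)(C)C)C(=O)O | intermediate
26 | (2R)-2-methyl-3-(TBS-oxy)propanoic 2,4,6-trichlorobenzoic anhydride | C[C@H](CO[Si](C)(C)C(C)(C)C)C(=O)OC(=O)c1c(Cl)cc(Cl)cc1Cl | intermediate (not isolated)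
27 | (1S)-1-[(2R,3R)-2-{(1Z)-2-[(TBS-oxy)methyl]hexa-1,5-dien-1-yl}-4-methylidene-5-oxooxolan-3-yl]-3-methylbut-3-en-1-yl (2R)-2-methyl-3-(TBS-oxy)propanoate | C=C1C(=O)O[C@H](/C=C(\CO[Si](C)(C)C(C)(C)C)CCC=C)[C@H]1[C@@H](OC(=O)[C@H](C)CO[Si](C)(C)C(C)(C)C)CC(C)=C | intermediate
28 | (3aR,4S,6Z,10Z,11aR)-6-methyl-3-methylidene-2-oxo-10-[(TBS-oxy)methyl]-2,3,3a,4,5,8,9,11a-octahydrocyclodeca[b]furan-4-yl (2R)-2-methyl-3-(TBS-oxy)propanoate | C=C1C(=O)O[C@@H]2/C=C(\CO[Si](C)(C)C(C)(C)C)CC/C=C(/C)C[C@H](OC(=O)[C@H](C)CO[Si](C)(C)C(C)(C)C)[C@@H]12 | intermediate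
29 | (3aR,4S,6Z,10Z,11aR)-10-(hydroxymethyl)-6-methyl-3-methylidene-2-oxo-2,3,3a,4,5,8,9,11a-octahydrocyclodeca[b]furan-4-yl (2R)-3-hydroxy-2-methylpropanoate | C=C1C(=O)O[C@@H]2/C=C(\CO)CC/C=C(/C)C[C@H](OC(=O)[C@H](C)CO)[C@@H]12 | target

**Step count and risks**
Total: 16 steps. Longest linear sequence: 13 steps (steps 1–9, 11, 14, 15, 16).

Step 5 (enantioselective alkynylation of a hindered (Z)-β,β-disubstituted enal; ee or sense may disappoint). The fallback sets out from 9 and 10 and comes back at 12. Compound 10 is deprotonated with n-BuLi (THF, −78 °C) to the lithium acetylide F1, which adds 1,2 to 9 to give the racemic propargylic alcohol F2. MnO2 (CH2Cl2, rt) oxidises it to the cross-conjugated ynone F3. Midland reduction with (R)-Alpine-Borane (B-isopinocampheyl-9-borabicyclo[3.3.1]nonane from (+)-α-pinene, neat, rt), in which the linear alkynyl group is the small substituent, then returns (4R)-12; this is the sense that gives (R)-oct-1-yn-3-ol from oct-1-yn-3-one.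

Step 11 (taken with step 10: aldehyde 19 is volatile and isomerises easily into conjugation, and two stereocentres depend on one transition state). The fallback sets out from 17 and comes back at 27. Commercial ethyl 2-(2-methyl-1,3-dioxolan-2-yl)acetate F4 is reduced (i-Bu2AlH, CH2Cl2, −78 °C) to the non-isomerisable 2-(2-methyl-1,3-dioxolan-2-yl)acetaldehyde F5. The same CrCl2 allylation with 17 (through 20) gives the ketal alcohol F6 with the same (4R,5R,1′S) sense. Yamaguchi esterification with 25 (through 26) gives the ketal ester F7, and PPTS in wet acetone (40 °C) unmasks the methyl ketone F8. Takai–Lombardo methylenation (Zn, CH2Br2, TiCl4, THF/CH2Cl2, 0 °C), which is non-basic and so spares the α-methylene lactone, the esters and the β-acyloxy ketone, then gives 27.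

Step 15 (ten-membered ring, trisubstituted alkene, possible engagement of the exocyclic enoate, geometry not guaranteed). The fallback sets out from 27 and comes back at 28. Me2NH (THF/MeOH, 0 °C) adds in conjugate fashion to the α-methylene lactone to give the amine adduct F9 (C11 epimers, inconsequential); this removes the competing enoate alkene and loosens the lactone. F9 is cyclised as its TsOH salt with the same ruthenium catalyst to the macrocyclic amine F10. MeI (MeCN, rt) gives the methiodide F11, and NaHCO3 (aq. EtOAc, rt) restores the exocyclic methylene by β-elimination, giving 28.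

**Further compounds**
F1 | step 5 | [3-(PMB-oxy)prop-1-yn-1-yl]lithium | [Li]C#CCOCc1ccc(OC)cc1
F2 | step 5 | (5Z)-6-[(TBS-oxy)methyl]-1-(PMB-oxy)deca-5,9-dien-2-yn-4-ol, racemic | COc1ccc(COCC#CC(O)/C=C(\CO[Si](C)(C)C(C)(C)C)CCC=C)cc1
F3 | step 5 | (5Z)-6-[(TBS-oxy)methyl]-1-(PMB-oxy)deca-5,9-dien-2-yn-4-one | COc1ccc(COCC#CC(=O)/C=C(\CO[Si](C)(C)C(C)(C)C)CCC=C)cc1
F4 | step 11 | ethyl 2-(2-methyl-1,3-dioxolan-2-yl)acetate (commercial) | CCOC(=O)CC1(C)OCCO1
F5 | step 11 | 2-(2-methyl-1,3-dioxolan-2-yl)acetaldehyde | O=CCC1(C)OCCO1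
F6 | step 11 | (4R,5R)-5-{(1Z)-2-[(TBS-oxy)methyl]hexa-1,5-dien-1-yl}-4-[(1S)-1-hydroxy-2-(2-methyl-1,3-dioxolan-2-yl)ethyl]-3-methylideneoxolan-2-one | C=C1C(=O)O[C@H](/C=C(\CO[Si](C)(C)C(C)(C)C)CCC=C)[C@H]1[C@@H](O)CC1(C)OCCO1
F7 | step 11 | (1S)-1-[(2R,3R)-2-{(1Z)-2-[(TBS-oxy)methyl]hexa-1,5-dien-1-yl}-4-methylidene-5-oxooxolan-3-yl]-2-(2-methyl-1,3-dioxolan-2-yl)ethyl (2R)-2-methyl-3-(TBS-oxy)propanoate | C=C1C(=O)O[C@H](/C=C(\CO[Si](C)(C)C(C)(C)C)CCC=C)[C@H]1[C@@H](OC(=O)[C@H](C)CO[Si](C)(C)C(C)(C)C)CC1(C)OCCO1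
F8 | step 11 | (1S)-1-[(2R,3R)-2-{(1Z)-2-[(TBS-oxy)methyl]hexa-1,5-dien-1-yl}-4-methylidene-5-oxooxolan-3-yl]-3-oxobutyl (2R)-2-methyl-3-(TBS-oxy)propanoate | C=C1C(=O)O[C@H](/C=C(\CO[Si](C)(C)C(C)(C)C)CCC=C)[C@H]1[C@@H](OC(=O)[C@H](C)CO[Si](C)(C)C(C)(C)C)CC(C)=O
F9 | step 15 | dimethylamine adduct of 27 at the exocyclic methylene (C11 epimers) | CN(C)CC1C(=O)O[C@H](/C=C(\CO[Si](C)(C)C(C)(C)C)CCC=C)[C@H]1[C@@H](OC(=O)[C@H](C)CO[Si](C)(C)C(C)(C)C)CC(C)=C
F10 | step 15 | dimethylamine adduct of 28 (13-dimethylamino-11,13-dihydro macrocycle, C11 epimers) | CN(C)CC1C(=O)O[C@@H]2/C=C(\CO[Si](C)(C)C(C)(C)C)CC/C=C(/C)C[C@H](OC(=O)[C@H](C)CO[Si](C)(C)C(C)(C)C)[C@@H]12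
F11 | step 15 | methiodide of F10 (trimethylammonium iodide) | C[N+](C)(C)CC1C(=O)O[C@@H]2/C=C(\CO[Si](C)(C)C(C)(C)C)CC/C=C(/C)C[C@H](OC(=O)[C@H](C)CO[Si](C)(C)C(C)(C)C)[C@@H]12.[I-]
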